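**The question.** If the gas feeds the nucleophile into the flask, then I keep the books of the electrophile, the limiting reagent, in shares of its charge, and I ask what share leaves per minute.

common to all: gas 11 mM (held)

|  | electrophile | free base | remark | time |
|---|---|---|---|---|
| grey | 0.030 M | 10 mM | run made earlier |  |
| beta | 0.020 M | 20.0 mM |  | 15 min |
| epsilon | 0.020 M | 10.0 mM |  | 15 min |
| delta | 0.020 M | 40.0 mM |  | 15 min |

- grey (time / min: electrophile / %, target / %): 1.50: 86, 13; 3.00: 67, 32; 5.00: 55, 43; 6.00: 48, 51; 8.00: 34, 62; 10.0: 26, 67

(standard deviation of a reading: 2 percentage points)

- at the start none of nucleophile is dissolved
- steps under discussion: gas <-> nucleophile; acid set free + free base <-> salt of the base; electrophile + nucleophile <-> acid set free + target; target <-> isomer of the product; nucleophile + acid set free <-> protonated nucleophile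
- no earlier run changes the charge of free base; that part of a forecast is a guess

- part of the electrophile that has reacted at the end, beta
- part of the electrophile that has reacted at the end, epsilon
- part of the electrophile that has reacted at the end, delta
- what raising the concentration of free base from its lowest to its highest value here does to the part of the electrophile that has reacted (changes below 5 percentage points count as none) (it falls / no change / it rises)

**First entry.** At 10.0 min the grey run holds 67% of its charge as target and 26% as electrophile. I book the missing 7.00% to the isomer of the product.

**Gas entry.** The grey run has used 74.0% of its charge, twice the 36.7% that dissolved nucleophile can match at saturation, so the gas must have delivered during the run. I take that delivery as an amount per minute, whatever the charge.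

**The draw.** The grey mean over 10.0 min, scaled to a charge of 0.020 M, gives 0.111 /min. This draw, the share of the charge that leaves per minute, is a reading and carries the scatter of the grey run.

**Closing the books.** At that draw the charge is cleared in 9.01 min, sooner than the 15 min allowed. Allowing a small tail, I book nearly all as reacted in beta, epsilon and delta. Free base in epsilon covers 50.0% of the charge, more than the 33.3% of the grey run, and the readings of the grey run put its reacted share at 74.0%, past that cover. So I guess no change from epsilon to delta, and it stays a guess.

**The forecast.** It gives 87% for beta, 87% for epsilon, 87% for delta, and no change: “First order means the starting concentration does not matter”. We agree on the trend, but I book more as reacted than it does.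

**The flask.** Epsilon ends at 98.4% reacted, beta at 99.2% and delta at 99.4%, and the change of 0.99 percentage points from epsilon to delta counts as no change.

    gas ⇌ nucleophile, rate k1*(csat - [nucleophile]) (kL = 0.480 /min)
    acid set free + free base ⇌ salt of the base, settled at all times (K = 8.90 × 10⁵ /M)
    electrophile + nucleophile ⇌ acid set free + target (K = 3.10, k = 50.0 /M/min)
    target ⇌ isomer of the product (K = 0.620, k = 0.0180 /min)
    nucleophile + acid set free ⇌ protonated nucleophile, settled at all times (K = 40000 /M)

**Draw reused.** At 15.0 min epsilon still holds 1.6% of its charge as electrophile. Read at 6.0 min, epsilon has reacted 66.0%, and the draw books 66.6%. For a neighbour of epsilon charged with 0.080 M of electrophile, the same amount per minute makes a draw of 0.0278 /min, which books 41.6% by 15 min, and that neighbour has reacted 50.8%.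

(The data were computed with constants of no real substance; noise was put on by code.)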